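Ring C of the flavonol is traced back to a 2H-chromene, and that chromene to an aryl 1-arylpropargyl ether. The feature exploited is that C4a of ring A is ortho to O1 and that O1, C2 (bearing ring B), C3 and C4 form a propargyl unit. One thermal operation (Claisen shift, hydrogen shift, oxa-6π closure) makes C4–C4a, restores O1–C2 and closes ring C. The precursor is the ether of 3-benzyloxy-2-bromophenol with 1-(4-benzyloxy-3-methoxyphenyl)prop-2-yn-1-ol. Its bromine blocks the ortho carbon between the two ring A oxygens and leaves with the benzyl groups in the later hydrogenolysis. The C3=C4 alkene is then oxidised to the 3-hydroxy-4-one.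

Key step: step 4

Assumption 1: the target is drawn as the free tris(hydrogen sulfate); step 8 delivers this form after proton exchange, and a salt would be preferred for storage because aryl hydrogen sulfates hydrolyse under their own acidity.
Assumption 2: 4-benzyloxy-3-methoxybenzaldehyde (O-benzylvanillin) and 2-bromoresorcinol are taken as purchased materials; 3, 7, 11 and 12 are racemates, and every stereocentre disappears at 14.

Step 1
Reactants: 1 4-benzyloxy-3-methoxybenzaldehyde; 2 ethynylmagnesium bromide
Product: 3 1-(4-benzyloxy-3-methoxyphenyl)prop-2-yn-1-ol (racemic)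
Conditions: HC≡CMgBr, THF, 0 °C; sat. aq. NH4Cl
Reagents that add atoms: ethynylmagnesium bromide 2, C#C[Mg]Br
Why: Grignard 1,2-addition of the alkynyl nucleophile to a non-enolisable aryl aldehyde should be clean, the carbinol centre forming without control (racemate, erased later), and the mild ammonium chloride quench avoids ionising the acid-sensitive propargylic benzylic alcohol.

Step 2
Reactants: 4 2-bromoresorcinol; 5 benzyl bromide
Product: 6 3-benzyloxy-2-bromophenol
Conditions: BnBr (1 equiv), K2CO3 (1 equiv), acetone, reflux; 4 in twofold excess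
Reagents that add atoms: benzyl bromide 5, BrCc1ccccc1
Why: Williamson ether synthesis on a symmetric diol, so either hydroxyl gives the same monoether, while the excess of 4 and the single equivalent of base should hold back the bis-ether and the unreacted diol is recoverable by aqueous base extraction and chromatography.

Step 3
Reactants: 3 1-(4-benzyloxy-3-methoxyphenyl)prop-2-yn-1-ol; 6 3-benzyloxy-2-bromophenol
Product: 7 1-benzyloxy-2-bromo-3-{[1-(4-benzyloxy-3-methoxyphenyl)prop-2-yn-1-yl]oxy}benzene (racemic)
Conditions: PPh3, DIAD, THF, 0 °C to rt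
Reagents that add atoms: none
Why: Mitsunobu etherification, in which the ortho-bromophenol is acidic enough to protonate the betaine and its phenoxide displaces the oxyphosphonium of the secondary propargylic alcohol at oxygen under neutral conditions; the centre stays racemic, which is of no consequence.

Step 4
Reactants: 7 1-benzyloxy-2-bromo-3-{[1-(4-benzyloxy-3-methoxyphenyl)prop-2-yn-1-yl]oxy}benzene
Product: 11 7-benzyloxy-8-bromo-2-(4-benzyloxy-3-methoxyphenyl)-2H-chromene (racemic), via allenyl cyclohexadienone 8 (not isolated), via ortho-allenylphenol 9 (not isolated), via ortho-quinone methide 10 (not isolated)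
Conditions: PhNEt2 (degassed), 190 °C
Reagents that add atoms: none
Why: A [3,3] sigmatropic shift of the aryl propargyl ether joins the alkyne terminus (C4) to the free ortho carbon (C4a) and gives dienone 8, which tautomerises to allenylphenol 9; a 1,5-hydrogen shift from O–H to the central allene carbon through a six-membered transition state then gives ortho-quinone methide 10 with the side chain syn to the carbonyl. The closest known reaction type is the thermal aryl propargyl ether Claisen rearrangement to 2H-chromenes in hot N,N-dialkylaniline, which tolerates 1-aryl substitution. Ring C closes by a thermal disrotatory oxa-6π electrocyclization of the oxatriene O1=C8a–C4a=C4–C3=C2, the carbonyl oxygen bonding to C2 and ring A regaining aromaticity. C2 is the only new stereocentre; nothing controls it, so 11 forms as a racemate, and the centre is erased when C2 becomes sp2 in step 6. The one selectivity required is the choice between the two ortho carbons of ring A, and the bromine on the carbon flanked by both oxygens secures it, because a shift onto that carbon gives a dienone that cannot tautomerise and should revert, so C4 ends up para to the benzyloxy group (7-oxygenation).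

Step 5
Reactants: 11 7-benzyloxy-8-bromo-2-(4-benzyloxy-3-methoxyphenyl)-2H-chromene
Product: 12 rac-(2R,3S,4S)-7-benzyloxy-8-bromo-2-(4-benzyloxy-3-methoxyphenyl)chromane-3,4-diol
Conditions: OsO4 (cat.), NMO, acetone/THF/H2O, rt; aq. Na2SO3
Reagents that add atoms: N-methylmorpholine N-oxide, C[N+]1([O-])CCOCC1; water, O; osmium tetroxide (catalytic oxygen carrier), O=[Os](=O)(=O)=O
Why: Catalytic osmium tetroxide syn-dihydroxylation of the cis-disubstituted styrenyl C3=C4 bond, with the oxidant expected to approach the face opposite the C2 aryl group and so set the 2,3-trans-3,4-cis relative configuration, which is irrelevant afterwards.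

Step 6
Reactants: 12 rac-(2R,3S,4S)-7-benzyloxy-8-bromo-2-(4-benzyloxy-3-methoxyphenyl)chromane-3,4-diol
Product: 14 7-benzyloxy-8-bromo-2-(4-benzyloxy-3-methoxyphenyl)-3-hydroxy-4H-chromen-4-one, via chromane-3,4-dione 13 (not isolated)
Conditions: (COCl)2, DMSO, CH2Cl2, −78 °C; Et3N, −78 °C to rt
Reagents that add atoms: none
Why: Swern oxidation of a vicinal diol, in which both alkoxysulfonium ions form before base is added so that glycol cleavage is avoided, should give dione 13, whose C2–H (benzylic, alpha to the C3 ketone and to O1) enolises under triethylamine to the hydrogen-bonded 4-pyranone tautomer, the flavonol, removing all stereocentres.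

Step 7
Reactants: 14 7-benzyloxy-8-bromo-2-(4-benzyloxy-3-methoxyphenyl)-3-hydroxy-4H-chromen-4-one
Product: 15 3,7-dihydroxy-2-(4-hydroxy-3-methoxyphenyl)-4H-chromen-4-one (geraldol)
Conditions: H2 (1 atm), 10% Pd/C, NaOAc, THF/MeOH, rt
Reagents that add atoms: none
Why: Catalytic hydrogenolysis should cleave both benzyl ethers and, with acetate taking up the hydrogen bromide, the aryl C–Br bond (hydrodehalogenation) in one operation, while the tetrasubstituted C2=C3 bond of the chromone, a vinylogous ester, is not expected to be reduced at atmospheric pressure.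

Step 8
Reactants: 15 3,7-dihydroxy-2-(4-hydroxy-3-methoxyphenyl)-4H-chromen-4-one
Product: 16 2-(3-methoxy-4-sulfooxyphenyl)-4-oxo-4H-chromene-3,7-diyl bis(hydrogen sulfate) (geraldol 3,7,4'-tri-O-sulfate, CNP0382475.0)
Conditions: SO3·pyridine (excess), pyridine, 65 °C; sulfonic acid resin (H+ form), H2O, 0 °C
Reagents that add atoms: sulfur trioxide–pyridine complex, O=S(=O)([O-])[n+]1ccccc1
Why: O-Sulfonation of phenolic and enolic hydroxyls with a sulfur trioxide–amine complex, where the absence of a 5-hydroxyl makes the trisulfate the exhaustive product and excess reagent with heating should drive the hydrogen-bonded 3-hydroxyl; cold proton exchange then gives the drawn acid form.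

Compound list
1 | 4-benzyloxy-3-methoxybenzaldehyde (O-benzylvanillin) | COc1cc(C=O)ccc1OCc1ccccc1 | starting material
2 | ethynylmagnesium bromide | C#C[Mg]Br | starting material
3 | 1-(4-benzyloxy-3-methoxyphenyl)prop-2-yn-1-ol (racemic) | COc1cc(C(O)C#C)ccc1OCc1ccccc1 | intermediate
4 | 2-bromoresorcinol (2-bromobenzene-1,3-diol) | Oc1cccc(O)c1Br | starting material
5 | benzyl bromide | BrCc1ccccc1 | starting material
6 | 3-benzyloxy-2-bromophenol | Oc1cccc(OCc2ccccc2)c1Br | intermediate
7 | 1-benzyloxy-2-bromo-3-{[1-(4-benzyloxy-3-methoxyphenyl)prop-2-yn-1-yl]oxy}benzene (racemic) | COc1cc(C(C#C)Oc2cccc(OCc3ccccc3)c2Br)ccc1OCc1ccccc1 | intermediate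
8 | 3-benzyloxy-2-bromo-6-[3-(4-benzyloxy-3-methoxyphenyl)propa-1,2-dien-1-yl]cyclohexa-2,4-dien-1-one (transient, configuration not defined) | O=C1C(Br)=C(OCc2ccccc2)C=CC1C=C=Cc1ccc(OCc2ccccc2)c(OC)c1 | intermediate
9 | 3-benzyloxy-2-bromo-6-[3-(4-benzyloxy-3-methoxyphenyl)propa-1,2-dien-1-yl]phenol (transient) | Oc1c(Br)c(OCc2ccccc2)ccc1C=C=Cc1ccc(OCc2ccccc2)c(OC)c1 | intermediate
10 | 3-benzyloxy-2-bromo-6-[3-(4-benzyloxy-3-methoxyphenyl)prop-2-en-1-ylidene]cyclohexa-2,4-dien-1-one (transient; side chain syn to the carbonyl) | O=C1C(Br)=C(OCc2ccccc2)C=C/C1=C/C=Cc1ccc(OCc2ccccc2)c(OC)c1 | intermediate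
11 | 7-benzyloxy-8-bromo-2-(4-benzyloxy-3-methoxyphenyl)-2H-chromene (racemic) | COc1cc(C2C=Cc3ccc(OCc4ccccc4)c(Br)c3O2)ccc1OCc1ccccc1 | intermediate
12 | rac-(2R,3S,4S)-7-benzyloxy-8-bromo-2-(4-benzyloxy-3-methoxyphenyl)chromane-3,4-diol (one enantiomer drawn) | COc1cc([C@@H]2[C@@H](O)[C@@H](O)c3ccc(OCc4ccccc4)c(Br)c3O2)ccc1OCc1ccccc1 | intermediate
13 | 7-benzyloxy-8-bromo-2-(4-benzyloxy-3-methoxyphenyl)chromane-3,4-dione (transient, racemic) | COc1cc(C2Oc3c(Br)c(OCc4ccccc4)ccc3C(=O)C2=O)ccc1OCc1ccccc1 | intermediate
14 | 7-benzyloxy-8-bromo-2-(4-benzyloxy-3-methoxyphenyl)-3-hydroxy-4H-chromen-4-one | COc1cc(-c2oc3c(Br)c(OCc4ccccc4)ccc3c(=O)c2O)ccc1OCc1ccccc1 | intermediate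
15 | 3,7-dihydroxy-2-(4-hydroxy-3-methoxyphenyl)-4H-chromen-4-one (geraldol) | COc1cc(-c2oc3cc(O)ccc3c(=O)c2O)ccc1O | intermediate
16 | 2-(3-methoxy-4-sulfooxyphenyl)-4-oxo-4H-chromene-3,7-diyl bis(hydrogen sulfate) | COc1cc(-c2oc3cc(OS(=O)(=O)O)ccc3c(=O)c2OS(=O)(=O)O)ccc1OS(=O)(=O)O | target

Total step count: 8. Longest linear sequence: 7 (step 1 or step 2, then steps 3 to 8).

Steps most likely to fail

Step 4. The propargylic C–O bond may heterolyse before the sigmatropic shift, since the carbon is benzylic to an electron-rich ring and the bromophenoxide is a good leaving group. The dienone formed reversibly at the brominated carbon may also be drained by intramolecular cycloaddition, and the electron-rich chromene may oligomerise at this temperature. The fallback builds ring C by a different logic and sets out from 1. A Claisen–Schmidt condensation (KOH, EtOH, rt) with purchased 1-(4-benzyloxy-2-hydroxyphenyl)ethanone F1 would give the chalcone (E)-1-(4-benzyloxy-2-hydroxyphenyl)-3-(4-benzyloxy-3-methoxyphenyl)prop-2-en-1-one F2. Algar–Flynn–Oyamada oxidation (H2O2, NaOH, MeOH, 0 °C to rt) would convert it into 7-benzyloxy-2-(4-benzyloxy-3-methoxyphenyl)-3-hydroxy-4H-chromen-4-one F3. Hydrogenolysis (H2, 10% Pd/C, THF/MeOH) would then rejoin the route at 15.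

Step 6. The double oxidation may stop after one carbinol, the glycol may cleave between C3 and C4, or the new enol may be methylthiomethylated by residual activated sulfoxide. The fallback separates the two oxidation events and sets out from 12. Activated MnO2 (CH2Cl2, rt) should oxidise only the benzylic C4 carbinol to rac-(2R,3R)-7-benzyloxy-8-bromo-2-(4-benzyloxy-3-methoxyphenyl)-3-hydroxychroman-4-one F4. Dehydrogenation of this dihydroflavonol with iodine and KOAc in AcOH at 100 °C would rejoin the route at 14.

Step 8. Sulfation of the hydrogen-bonded 3-hydroxyl may stay incomplete, and sulfate groups may be lost by acid hydrolysis during isolation of the polar product. The fallback uses protected sulfate diesters that can be purified on silica and sets out from 15. 2,2,2-Trichloroethyl chlorosulfate with Et3N and DMAP in THF would give geraldol 3,7,4'-tris(2,2,2-trichloroethyl sulfate) F5. Reductive removal of the trichloroethyl groups (Zn, HCO2NH4, MeOH, rt) followed by cold proton exchange would rejoin the route at 16.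

Further compounds
F1 | step 4 | 1-(4-benzyloxy-2-hydroxyphenyl)ethanone (purchased) | CC(=O)c1ccc(OCc2ccccc2)cc1O
F2 | step 4 | (E)-1-(4-benzyloxy-2-hydroxyphenyl)-3-(4-benzyloxy-3-methoxyphenyl)prop-2-en-1-one | COc1cc(/C=C/C(=O)c2ccc(OCc3ccccc3)cc2O)ccc1OCc1ccccc1
F3 | step 4 | 7-benzyloxy-2-(4-benzyloxy-3-methoxyphenyl)-3-hydroxy-4H-chromen-4-one | COc1cc(-c2oc3cc(OCc4ccccc4)ccc3c(=O)c2O)ccc1OCc1ccccc1
F4 | step 6 | rac-(2R,3R)-7-benzyloxy-8-bromo-2-(4-benzyloxy-3-methoxyphenyl)-3-hydroxychroman-4-one | COc1cc([C@@H]2[C@@H](O)C(=O)c3ccc(OCc4ccccc4)c(Br)c3O2)ccc1OCc1ccccc1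
F5 | step 8 | geraldol 3,7,4'-tris(2,2,2-trichloroethyl sulfate) | COc1cc(-c2oc3cc(OS(=O)(=O)OCC(Cl)(Cl)Cl)ccc3c(=O)c2OS(=O)(=O)OCC(Cl)(Cl)Cl)ccc1OS(=O)(=O)OCC(Cl)(Cl)Cl
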